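The route rests on cutting the C3–OAc bond. The tertiary allylic acetate at C3, taken with its C1=C2 vinyl group, equals acetic acid added across a C1=C2=C3 allene. One rhodium-catalysed hydroacetoxylation puts hydrogen on C2 and acetate on C3. This creates the 3R centre next to the finished 4S coumarate and avoids esterifying a crowded C3 carbinol, during which the neighbouring acyl group could shift. The chain stays acyclic and the arene is a spectator. The precursor is the TBS-protected p-coumarate of (S)-3,7-dimethylocta-1,2,6-trien-4-ol, a 1,1-disubstituted allene whose C3 carries methyl and C4. It is assembled by enantioselective allenylboration of 4-methylpent-3-enal and Steglich esterification. Desilylation ends the route.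

Key step: step 6

Assumption: Re-face attack under (R)-TRIP in step 3 is inferred from related allyl- and allenylborations of aldehydes and is to be checked by Mosher ester analysis, whereas the sense of (R,R)-DIOP at a fully substituted allyl terminus in step 6 cannot be derived from precedent, so the equally available antipode replaces it if the first run favours the 3S epimer.

Step 1
Reactants: 1 4-methylpent-3-en-1-ol
Product: 2 4-methylpent-3-enal
Conditions: Dess–Martin periodinane (1.1 equiv), NaHCO3 (2.5 equiv), CH2Cl2, 0 °C to rt; pentane, short silica plug; solvent exchanged to toluene at 0 °C without taking to dryness, used at once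
Reagents that add atoms: none
Why: Dess–Martin oxidation stops at the aldehyde, and the bicarbonate-buffered, amine-free medium gives the β,γ-double bond little chance to slip into conjugation.

Step 2
Reactants: 3 prop-1-ynyllithium; 4 2-(iodomethyl)-4,4,5,5-tetramethyl-1,3,2-dioxaborolane
Product: 6 but-2-yn-1-ylboronic acid pinacol ester, via lithium boronate complex 5 (not isolated)
Conditions: THF, −78 °C, then rt, 12 h; aq. NH4Cl; bulb-to-bulb distillation
Reagents that add atoms: none
Why: In this Matteson homologation the alkynyl group shifts from boron to carbon with loss of iodide, which places boron unambiguously on the propargylic CH2, whereas metal-catalysed borylation of but-2-ynyl halides or carbonates runs SN2' and gives the allenyl isomer that would lead to a homopropargylic alcohol.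

Step 3
Reactants: 2 4-methylpent-3-enal; 6 but-2-yn-1-ylboronic acid pinacol ester
Product: 8 (S)-3,7-dimethylocta-1,2,6-trien-4-ol, via allenyl carbinol pinacol borate 7 (not isolated)
Conditions: (R)-TRIP [(R)-3,3'-bis(2,4,6-triisopropylphenyl)-1,1'-binaphthyl-2,2'-diyl hydrogen phosphate] (5 mol %), 4 Å MS, toluene, −30 °C; aq. NaHCO3 work-up
Reagents that add atoms: none
Why: In this chiral-phosphoric-acid-catalysed allenylboration the propargylic boronate reacts at its γ-carbon (SE2') through a closed six-membered transition state, which turns the alkyne into the C1=C2=C3 allene with methyl on C3, while the acid, hydrogen-bonded to a pinacol oxygen and the formyl hydrogen, exposes the Re face of 2 and so sets 4S.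

Step 4
Reactants: 9 p-coumaric acid
Product: 11 (E)-3-[4-(tert-butyldimethylsilyloxy)phenyl]acrylic acid, via bis-silylated coumarate 10 (not isolated)
Conditions: TBSCl (2.3 equiv), imidazole (5 equiv), DMF, rt; aqueous work-up; crude in THF/H2O, K2CO3 (1 equiv), rt, 1 h; 1 M HCl to pH 4 at 0 °C
Reagents that add atoms: tert-butyldimethylsilyl chloride, CC(C)(C)[Si](C)(C)Cl
Why: Exhaustive silylation is followed by selective hydrolysis, because the silyl ester is far more labile to mild aqueous base than the aryl silyl ether, so only the carboxyl group is released and the E alkene is untouched.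

Step 5
Reactants: 8 (S)-3,7-dimethylocta-1,2,6-trien-4-ol; 11 (E)-3-[4-(tert-butyldimethylsilyloxy)phenyl]acrylic acid
Product: 12 (S)-3,7-dimethylocta-1,2,6-trien-4-yl (E)-3-[4-(tert-butyldimethylsilyloxy)phenyl]acrylate
Conditions: DCC (1.2 equiv), DMAP (0.2 equiv), CH2Cl2, 0 °C to rt
Reagents that add atoms: none
Why: In the Steglich esterification the acylpyridinium species acylates the carbinol oxygen without touching the C4–O bond, so 4S is retained, and the allene, both alkenes and the aryl silyl ether are inert to DCC/DMAP.

Step 6
Reactants: 12 (S)-3,7-dimethylocta-1,2,6-trien-4-yl (E)-3-[4-(tert-butyldimethylsilyloxy)phenyl]acrylate; 13 acetic acid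
Product: 14 (3R,4S)-3-acetoxy-3,7-dimethylocta-1,6-dien-4-yl (E)-3-[4-(tert-butyldimethylsilyloxy)phenyl]acrylate
Conditions: [Rh(cod)Cl]2 (5 mol %), (R,R)-DIOP [(4R,5R)-4,5-bis(diphenylphosphinomethyl)-2,2-dimethyl-1,3-dioxolane] (12 mol %), Cs2CO3 (10 mol %), AcOH (3 equiv), 1,2-dichloroethane, 0 °C to rt, stopped as soon as 12 is consumed
Reagents that add atoms: acetic acid (compound 13), CC(=O)O
Why: Proposed new method: acetic acid adds through its O–H bond to the monovalent rhodium diphosphine complex to give a trivalent rhodium hydride acetate; the allene binds through its unhindered C1=C2 π bond, hydride migrates to the central C2, and the π-allyl complex spanning C1–C3 collapses by inner-sphere C–O bond formation at its fully substituted end C3, which leaves C1=C2 as the vinyl group. The closest known reaction type is the rhodium/DIOP-catalysed branched-selective addition of carboxylic acids to terminal monosubstituted allenes, which gives secondary allylic esters; the new element is C–O bond formation at a quaternary allyl terminus flanked by an acyloxy-bearing carbon. No ring is closed. The only new stereocentre, C3, is set by the allyl face from which acetate is delivered: the two faces interconvert by π–σ–π exchange through the C1-bound σ-allyl form, the bulkier C4 branch takes the syn position and methyl the anti position, and the chiral diphosphine, reinforced or opposed by the resident 4S centre, selects the diastereomeric complex that eliminates faster (Curtin–Hammett control). The step needs branched over linear regiochemistry, 3R over 3S facial selectivity and chemoselectivity for the allene; the cumulated diene is the only π system reactive enough to insert into Rh–H under these mild conditions, so the C6=C7 alkene and the cinnamoyl C=C remain spectators, and the silyl ether removes the competing phenolic O–H. The electron-withdrawing acyloxy group on C4, the low temperature and the excess acid should slow re-ionisation of the tertiary acetate, so the kinetic branched product should persist.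

Step 7
Reactants: 14 (3R,4S)-3-acetoxy-3,7-dimethylocta-1,6-dien-4-yl (E)-3-[4-(tert-butyldimethylsilyloxy)phenyl]acrylate
Product: 15 (3R,4S)-3-acetoxy-3,7-dimethylocta-1,6-dien-4-yl (E)-3-(4-hydroxyphenyl)acrylate (target)
Conditions: TBAF (1.1 equiv) premixed with AcOH (1.1 equiv), THF, 0 °C, 30 min
Reagents that add atoms: none
Why: In this fluoride-mediated desilylation the aryl silyl ether, with phenoxide as leaving group, is cleaved quickly, and the acetic acid buffer protonates the phenoxide at once, so neither the C3 acetate nor the C4 coumarate is attacked and both stereocentres stay as set.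

Compound list
1 | 4-methylpent-3-en-1-ol | CC(C)=CCCO | starting material
2 | 4-methylpent-3-enal | CC(C)=CCC=O | intermediate
3 | prop-1-ynyllithium | [Li]C#CC | starting material
4 | 2-(iodomethyl)-4,4,5,5-tetramethyl-1,3,2-dioxaborolane | ICB1OC(C)(C)C(C)(C)O1 | starting material
5 | lithium (iodomethyl)(prop-1-ynyl)pinacolatoborate | [Li+].CC#C[B-]1(CI)OC(C)(C)C(C)(C)O1 | intermediate
6 | but-2-yn-1-ylboronic acid pinacol ester | CC#CCB1OC(C)(C)C(C)(C)O1 | intermediate
7 | (S)-3,7-dimethylocta-1,2,6-trien-4-yl pinacol borate | C=C=C(C)[C@H](CC=C(C)C)OB1OC(C)(C)C(C)(C)O1 | intermediate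
8 | (S)-3,7-dimethylocta-1,2,6-trien-4-ol | C=C=C(C)[C@H](CC=C(C)C)O | intermediate
9 | p-coumaric acid | O=C(O)/C=C/c1ccc(O)cc1 | starting material
10 | tert-butyldimethylsilyl (E)-3-[4-(tert-butyldimethylsilyloxy)phenyl]acrylate | CC(C)(C)[Si](C)(C)OC(=O)/C=C/c1ccc(O[Si](C)(C)C(C)(C)C)cc1 | intermediate
11 | (E)-3-[4-(tert-butyldimethylsilyloxy)phenyl]acrylic acid | O=C(O)/C=C/c1ccc(O[Si](C)(C)C(C)(C)C)cc1 | intermediate
12 | (S)-3,7-dimethylocta-1,2,6-trien-4-yl (E)-3-[4-(tert-butyldimethylsilyloxy)phenyl]acrylate | C=C=C(C)[C@H](CC=C(C)C)OC(=O)/C=C/c1ccc(O[Si](C)(C)C(C)(C)C)cc1 | intermediate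
13 | acetic acid | CC(=O)O | starting material
14 | (3R,4S)-3-acetoxy-3,7-dimethylocta-1,6-dien-4-yl (E)-3-[4-(tert-butyldimethylsilyloxy)phenyl]acrylate | C=C[C@@](C)(OC(C)=O)[C@H](CC=C(C)C)OC(=O)/C=C/c1ccc(O[Si](C)(C)C(C)(C)C)cc1 | intermediate
15 | (3R,4S)-3-acetoxy-3,7-dimethylocta-1,6-dien-4-yl (E)-3-(4-hydroxyphenyl)acrylate | C=C[C@@](C)(OC(C)=O)[C@H](CC=C(C)C)OC(=O)/C=C/c1ccc(O)cc1 | target

Total step count: 7. Longest linear sequence: 5 steps (1, 3, 5, 6, 7).

Steps most likely to fail

Step 6. Several processes could compete:
- C–O bond formation at the open C1 end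
- β-hydride loss from the allyl complex to 1,3-dienes
- rhodium-induced departure of the C4 coumarate
- poor facial selectivity at C3
- re-ionisation of the product

The fallback uses known chemistry, sets out from aldehyde 2 (with acid 11 as partner) and comes back at 14. It builds the C3–C4 bond and both stereocentres together by a Brown allylboration with a γ-borylated reagent. Copper-catalysed SN2' borylation of but-2-ynyl methyl carbonate (B2pin2, CuOtBu, Xantphos, THF) gives buta-2,3-dien-2-ylboronic acid pinacol ester F1. Hydroboration at C1 with (+)-Ipc2BH, made from (−)-α-pinene, followed by warming in toluene gives the equilibrated γ-boryl allylborane F2, in which the pinacol boronate stands trans to the CH2B carbon. At −78 °C this reagent adds to the Re face of 2 through a chair transition state to give the anti borinate adduct F3. NaOH/H2O2 then oxidises all C–B bonds with retention to (3R,4S)-3,7-dimethylocta-1,6-diene-3,4-diol F4. DCC/DMAP esterification with 11 takes only the secondary C4 hydroxyl and gives the C3-hydroxy C4-coumarate F5. Ac2O, Et3N and DMAP in CH2Cl2 acetylate the tertiary alcohol to 14.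

Step 3. The β,γ-double bond of 2 may drift into conjugation under the acid catalyst, an uncatalysed background addition may compete, and facial selectivity may be modest with an unbranched aliphatic aldehyde. The fallback sets out from 2 and comes back at 8. It replaces boron and Brønsted acid by a catalytic asymmetric Nozaki–Hiyama–Kishi allenylation under neutral conditions. The reagents are 1-bromobut-2-yne, CrCl2 (10 mol %), a chiral tridentate carbazole bis(oxazoline) ligand of the antipode that directs Re-face attack, Mn powder, TMSCl and iPr2NEt in THF. The γ-substituted propargylchromium species reacts at its γ-carbon to give (S)-3,7-dimethylocta-1,2,6-trien-4-yl trimethylsilyl ether F6. TBAF in THF at 0 °C releases 8.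

Step 1. The volatile aldehyde may be lost on solvent exchange, and it may isomerise on silica or on standing. The fallback sets out from 1 and comes back at 8, bypassing 2 and 6. TEMPO/PhI(OAc)2 in MeCN/H2O takes 1 straight to the non-volatile 4-methylpent-3-enoic acid F7. CDI and MeNHOMe·HCl give the Weinreb amide F8. Lithiated 3-methoxyprop-1-yne (nBuLi, THF, −78 °C) gives 1-methoxy-7-methyloct-6-en-2-yn-4-one F9 (Weinreb ketone synthesis). Noyori asymmetric transfer hydrogenation with Ru[(S,S)-TsDPEN](p-cymene) in iPrOH at rt, without added base, gives (S)-1-methoxy-7-methyloct-6-en-2-yn-4-ol F10. MeMgBr (3 equiv) with CuBr (10 mol %) in Et2O at 0 °C then displaces methoxide in the SN2' sense. This places methyl on C3 and unfolds the terminal allene of 8 without touching C4.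

Further compounds
F1 | step 6 | buta-2,3-dien-2-ylboronic acid pinacol ester | C=C=C(C)B1OC(C)(C)C(C)(C)O1
F2 | step 6 | bis[(+)-isopinocampheyl][(Z)-3-(4,4,5,5-tetramethyl-1,3,2-dioxaborolan-2-yl)but-2-en-1-yl]borane (boronate trans to CH2B) | C[C@@H]1[C@@H](B(C/C=C(\C)B2OC(C)(C)C(C)(C)O2)[C@H]3C[C@H]4C[C@@H]([C@@H]3C)C4(C)C)C[C@H]5C[C@@H]1C5(C)C
F3 | step 6 | diisopinocampheylborinate of the anti C3-(pinacolboryl) C4-carbinol adduct | C=C[C@@](C)(B1OC(C)(C)C(C)(C)O1)[C@H](CC=C(C)C)OB([C@H]2C[C@H]3C[C@@H]([C@@H]2C)C3(C)C)[C@H]4C[C@H]5C[C@@H]([C@@H]4C)C5(C)C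
F4 | step 6 | (3R,4S)-3,7-dimethylocta-1,6-diene-3,4-diol | C=C[C@@](C)(O)[C@H](CC=C(C)C)O
F5 | step 6 | (3R,4S)-3-hydroxy-3,7-dimethylocta-1,6-dien-4-yl (E)-3-[4-(tert-butyldimethylsilyloxy)phenyl]acrylate | C=C[C@@](C)(O)[C@H](CC=C(C)C)OC(=O)/C=C/c1ccc(O[Si](C)(C)C(C)(C)C)cc1
F6 | step 3 | (S)-3,7-dimethylocta-1,2,6-trien-4-yl trimethylsilyl ether | C=C=C(C)[C@H](CC=C(C)C)O[Si](C)(C)C
F7 | step 1 | 4-methylpent-3-enoic acid | CC(C)=CCC(=O)O
F8 | step 1 | N-methoxy-N,4-dimethylpent-3-enamide | CC(C)=CCC(=O)N(C)OC
F9 | step 1 | 1-methoxy-7-methyloct-6-en-2-yn-4-one | COCC#CC(=O)CC=C(C)C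
F10 | step 1 | (S)-1-methoxy-7-methyloct-6-en-2-yn-4-ol | COCC#C[C@H](CC=C(C)C)O
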